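## The problem

Target 30 is a bisabolane diester. Its cyclohexane ring (C1 methylene, C2–C3 epoxide with the methyl on C3, C4 carbinol, C5 angelate carbon, C6 chain-bearing carbon) is joined through the single C6–C7 bond to a chain in which C7 carries the exocyclic methylene C14, C8 the second angelate, C9 is a methylene and C10–C11 form a terminal trisubstituted epoxide. The ring holds five contiguous stereocenters (2S,3R,4R,5R,6S) with the epoxide oxygen, the C4 hydroxyl, the C5 acyloxy group and the C6 chain all on one face; this array would be lost if C5 or C6 could equilibrate next to a carbonyl group. Inside the ring the centers can steer one another, since a free C4 hydroxyl can deliver an oxidant to C2=C3. C8 (S) and C10 (R) are insulated from the ring by the sp2 carbon C7 and by C9, so they must be set by reagents. The (Z)-angelates isomerise to tiglates under nucleophilic catalysis, both epoxides are acid-labile, and the free C4 hydroxyl lies between an epoxide and the C5 ester, so base invites acyl shift and epoxide migration. The esters, the chain epoxide and the free hydroxyl therefore have to appear late, and O4 has to be told apart from O5 from the start. The feature that opens the problem is the all-cis triad C4–O, C5–O, C6–C7 beside a C2=C3 bond with the methyl on C3: with the C5 oxygen traded for a carbonyl carbon this is the endo adduct of a 1-oxygenated 2-methylbutadiene and a cis-locked dienophile, and a Baeyer–Villiger reaction returns the oxygen with retention.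

## Retrosynthesis

**30 ⇒ 29 ⇒ 28.** The O–Si bond at C4 and then the two C–O bonds of the chain epoxide are cut. The 2,2-dimethyloxirane is the most acid-labile unit and C10 has no neighbour to control it, so it is made last among the skeletal operations by a Shi epoxidation of 28. Carrying it in from a fragment would require a β,γ-epoxy aldehyde, which would not survive. The forward reaction must pick C10=C11 out of four olefins; by then C2=C3 is already an epoxide and the others are electron-poor or 1,1-disubstituted next to an ester.

**28 ⇒ 27 ⇒ 25 + 26.** The C5 ester C–O bond and then the C8 ester C–O bond are cut, each returning one molecule of angelic acid 26. Acylating C5 earlier would expose an angelate to the organometallic and hydride reagents of the chain synthesis, so both esters follow the last C–C bond formation and the C8 reduction. The precursor 25 has only two free hydroxyls because O4 carries a silyl group, and they differ in accessibility: the allylic C8 hydroxyl is open, whereas the C5 hydroxyl sits between the cis silyl ether and the cis C6 chain. The forward acylations are therefore staged, mild for C8 (giving 27) and forcing for C5 (giving 28), and both must proceed without Z to E isomerisation.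

**25 ⇒ 24 ⇒ 23 ⇒ 22 ⇒ 19 + 21.** The C7–C8 bond is cut between alkenyl triflate 19 and aldehyde 21. Cutting C8–C9 would need a 2-substituted acrolein and a linear-selective prenyl metal. Adding an oxygenated C8 nucleophile to a C7 carbonyl would leave C6 next to a ketone during a basic olefination. The Nozaki–Hiyama–Kishi coupling keeps C7 sp2 and tolerates acetate, epoxide and silyl ether. No substrate control at C8 can be counted on, so the carbinol 22 is oxidised to enone 23 and reduced under catalyst control to 24; cleavage of the C5 acetate then gives 25.

**19 ⇒ 18 ⇒ 17 ⇒ 16.** The C7–C14 bond is cut: methyl addition to aldehyde 16, oxidation and kinetic enol triflate formation. This turns the aldehyde carbon delivered by the cycloaddition into an alkenyl nucleophile with C6 untouched.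

**16 ⇒ 13 ⇒ 11.** The C5–O bond is traced to the C5–acetyl bond of 11 (Baeyer–Villiger, retention) and the ring epoxide to C2=C3 (delivery by the free C4 hydroxyl). Both are done by one peracid before any chain olefin exists, since a peracid would not spare C10=C11 later. The hydroxyl is then silylated and the acetal opened to 16.

**11 ⇒ 9 ⇒ 8.** The acetyl group comes from the ester of 9 through a Weinreb amide. Ester and acetal come from the lactone acetal of 8 by acidic methanolysis, which uses the built-in difference between the acid-level and the aldehyde-level carbon and frees the C4 hydroxyl.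

**8 ⇒ 2 + 7.** The C4–C5 and C6–C1 bonds are cut. A cycloaddition sets C4, C5 and C6 at once and puts the olefin at C2=C3; stepwise ring constructions would have to build the all-cis triad against sterics. Diene 2 and butenolide 7 have between them a single stereocenter on the reacting skeleton. The forward reaction must be regioselective, endo-selective and anti to the menthyloxy group.

**2 ⇐ 1; 7 ⇐ 5 + 6; 5 ⇐ 3.** The diene is the silyl dienol ether of aldehyde 1. The butenolide comes from photooxygenation of furfural 3 and acetalisation of 5 with menthol 6, with crystallisation of the (5R) epimer.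

## Roads not taken

Alternative 1: The ring would come from (−)-shikimic acid A1, whose three oxygens map onto C4, C3 and C2. The cut is the C3–methyl bond together with the C2–O bond of the ring epoxide. In the forward key step MeMgBr adds to the C3 ketone of keto mesylate A2 from the face opposite the C4 p-methoxybenzyl ether, and the tertiary alkoxide displaces the trans C2 mesylate to give epoxy enoate A3. Merits: the chiral pool supplies C4 and, through one stereospecific operation, the epoxide cis to O4, and the C7 carbon is already on C6 as an ester. Weak points: A3 lacks the C5 oxygen and the C6 hydrogen. Both would have to be added across the electron-poor C5=C6 bond, the oxygen on the face that already carries the C4 ether and the epoxide, without a directing group, and the epoxide would have to survive the whole chain synthesis. Comparison: for C2–C4 this road is shorter and more secure than the chosen plan, which depends on a directed epoxidation (step 7) and spends steps 6 and 7 on the C5 oxygen. The chosen plan sets against this that the hardest element, the all-cis C4–C5–C6 triad, is made in one step under predictable control.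

Alternative 2: The cut is the C6–C1 bond. In the forward key step the enolate of the 6-methyl-6-vinyl δ-lactone A4 (C4 and C5 oxygens as a cis acetonide) is O-silylated (KN(SiMe3)2, Me3SiCl) and rearranges through a boat transition state (Ireland–Claisen ring contraction). C6–C1 forms, the lactone C3–O bond breaks, C2=C3 appears and acid A5 results. Merits: both ring oxygens are present from the start, so no carbon-to-oxygen exchange is needed; C6 is set by intramolecular chirality transfer; the C6 carboxylic acid is at the right oxidation level for a chain ketone; the olefin sits at C2=C3. Weak points: A4 needs a tertiary allylic center and a cis diol, which means a multistep sugar-based preparation. O4 and O5 arrive as one acetonide and would have to be told apart later for mono-angeloylation at C5, with acid needed to open the acetonide. Comparison: after its key step this road is closer to the target than the chosen one and is the better of the two in redox economy. The chosen plan sets against it two simple precursors and oxygens that are differentiated by construction (O4 a silyl ether, O5 still a carbon).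

Key step: step 4

Remark: positions are named by the bisabolane numbering defined above; 4-methylpent-3-enal (21) is taken to be too prone to double-bond migration to be stocked and is made fresh.

## Route

Step 1
Reactants: 1 (E)-2-methylbut-2-enal
Product: 2 (1E)-1-(tert-butyldimethylsilyloxy)-2-methylbuta-1,3-diene
Conditions: tBuMe2SiOTf, Et3N, Et2O, 0 °C → rt
Reagents that add atoms: tert-butyldimethylsilyl trifluoromethanesulfonate, CC(C)(C)[Si](C)(C)OS(=O)(=O)C(F)(F)F
Why: O-silylation of the enal with γ-deprotonation (silyl dienol ether formation); reaction through the s-trans enal places oxygen trans to the vinyl group and so gives the (1E) diene.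

Step 2
Reactants: 3 furfural
Product: 5 5-hydroxyfuran-2(5H)-one (racemic), via furfural endoperoxide 4 (not isolated)
Conditions: O2, visible light, rose bengal (C20H2Cl4I4Na2O5, cat.), MeOH, rt
Reagents that add atoms: dioxygen, O=O
Why: Singlet-oxygen [4+2] photooxygenation of the furan; methanolysis of the endoperoxide expels the formyl carbon as methyl formate and leaves the hydroxybutenolide.

Step 3
Reactants: 5 5-hydroxyfuran-2(5H)-one; 6 (−)-menthol
Product: 7 (5R)-5-[(1R,2S,5R)-menthyloxy]furan-2(5H)-one
Conditions: (+)-10-camphorsulfonic acid (cat.), toluene, reflux, water separator; crystallisation from hexane, mother liquor re-equilibrated with acid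
Reagents that add atoms: none
Why: Acid-catalysed acetalisation of the pseudo-acid gives both acetal epimers; the (5R) epimer crystallises and the acetal center epimerises under acid, so recycling should funnel the material into 7 (crystallisation-driven diastereomer enrichment).

Step 4
Reactants: 2 (1E)-1-(tert-butyldimethylsilyloxy)-2-methylbuta-1,3-diene; 7 (5R)-5-[(1R,2S,5R)-menthyloxy]furan-2(5H)-one
Product: 8 (3R,3aR,7R,7aR)-7-(tert-butyldimethylsilyloxy)-3-[(1R,2S,5R)-menthyloxy]-6-methyl-3a,4,7,7a-tetrahydro-2-benzofuran-1(3H)-one
Conditions: toluene, 115 °C, sealed tube, excess 2, 2,6-di-tert-butyl-4-methylphenol (trace)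
Reagents that add atoms: none
Why: Concerted, asynchronous normal-demand [4+2] cycloaddition (diene HOMO, butenolide LUMO); the closest known reaction type is the thermal Diels–Alder reaction of 5-alkoxyfuran-2(5H)-ones with 1-oxygenated butadienes. The cyclohexene ring closes directly by intermolecular cycloaddition, suprafacial on both partners, through the C4–C5 and C6–C1 bonds, cis-fused to the lactone. Regiochemistry follows the silyloxy donor: the largest HOMO coefficient lies on the unsubstituted diene terminus, which pairs with the butenolide β-carbon, so the silyloxy carbon bonds to the α-carbon and the weaker opposing bias of the 2-methyl group is overridden. C6 is set by approach anti to the menthyloxy group on the adjacent acetal carbon. C5 is cis to C6 because the dienophile geometry is ring-locked. C4 is set by the endo orientation of the lactone carbonyl combined with the (1E) diene geometry, which puts the silyloxy group cis to the C5 carbonyl. The step needs regio-, facial and endo selectivity; the strong 1-oxygen donor, the acetal substituent beside the reacting carbon and secondary orbital overlap with the lactone carbonyl secure them. The methyl group ends on C3 of a C2=C3 olefin.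

Step 5
Reactants: 8 cycloadduct
Product: 9 methyl (1R,2R,6R)-6-(dimethoxymethyl)-2-hydroxy-3-methylcyclohex-3-ene-1-carboxylate
Conditions: HCl (0.5 M in MeOH), HC(OMe)3, 0 °C → rt; Et3N added before concentration
Reagents that add atoms: methanol, CO; trimethyl orthoformate, COC(OC)OC
Why: Acid-catalysed acetal exchange opens the pseudo-ester through the alkoxy-stabilised oxocarbenium ion, Fischer esterification of the released acid and methanolysis of the silyl ether follow; C5 and C6 are not enolised under these conditions and the acid is neutralised before the solvent is removed so that the open dimethyl acetal is kept.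

Step 6
Reactants: 9 hydroxy ester acetal
Product: 11 1-[(1R,2R,6R)-6-(dimethoxymethyl)-2-hydroxy-3-methylcyclohex-3-en-1-yl]ethan-1-one, via Weinreb amide 10 (not isolated)
Conditions: MeNH(OMe)·HCl, MeMgCl (excess), THF, −20 → 0 °C; aq. NH4Cl
Reagents that add atoms: methylmagnesium chloride, C[Mg]Cl; N,O-dimethylhydroxylamine hydrochloride, CNOC.Cl (atoms kept only in intermediate 10)
Why: One-pot Weinreb ketone synthesis from an ester: the magnesium amide converts the ester into the N-methoxy-N-methylamide, and the second Grignard addition stops at the chelated tetrahedral intermediate. The ketone is released only on quench, so C5 is never exposed to base as a ketone.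

Step 7
Reactants: 11 hydroxy ketone
Product: 13 epoxy acetate (C5 acetate, free C4 hydroxyl, cis-2,3-epoxide, C7 dimethyl acetal; all four ring substituents on one face), via epoxy ketone 12 (not isolated)
Conditions: mCPBA (3 equiv), NaHCO3, CH2Cl2, 0 °C → rt
Reagents that add atoms: 3-chloroperbenzoic acid, O=C(OO)c1cccc(Cl)c1
Why: Hydroxyl-directed peracid epoxidation: the trisubstituted olefin reacts first and the C4 hydroxyl delivers the peracid by hydrogen bonding to its own face, setting C2 and C3 cis to O4. Baeyer–Villiger oxidation of the acetyl group follows, with migration of the secondary C5 in preference to methyl and retention at C5.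

Step 8
Reactants: 13 epoxy acetate
Product: 16 aldehyde (C7 formyl, C4 triethylsilyl ether, C5 acetate, cis-2,3-epoxide), via silyl ether acetal 14 (not isolated), via lutidinium triflate 15 (not isolated)
Conditions: Et3SiOTf (3 equiv), 2,6-lutidine, CH2Cl2, −78 → 0 °C; then H2O
Reagents that add atoms: triethylsilyl trifluoromethanesulfonate, CC[Si](CC)(CC)OS(=O)(=O)C(F)(F)F; water, O; 2,6-lutidine, Cc1cccc(C)n1 (atoms kept only in intermediate 15)
Why: The silyl triflate first silylates the hindered C4 hydroxyl at low temperature, then converts the dimethyl acetal into the N-(α-methoxyalkyl)pyridinium salt, which water hydrolyses to the aldehyde (silyl triflate–pyridine base acetal cleavage). No protic acid or base is present, so the epoxide and the C6 center α to the aldehyde should stay intact.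

Step 9
Reactants: 16 aldehyde
Product: 17 C7 methyl carbinol (both C7 epimers)
Conditions: MeMgBr, THF, −78 °C; aq. NH4Cl at −78 °C
Reagents that add atoms: methylmagnesium bromide, C[Mg]Br
Why: Grignard addition to the aldehyde, which is far more electrophilic than the acetate at −78 °C; the cold quench limits acetyl transfer to the new alkoxide, and the new center is removed in the next step.

Step 10
Reactants: 17 methyl carbinol
Product: 18 C7 methyl ketone
Conditions: Dess–Martin periodinane, NaHCO3, CH2Cl2, 0 °C → rt
Reagents that add atoms: none
Why: Dess–Martin oxidation under buffered, non-basic conditions, so the C6 center next to the new ketone and the β-acetoxy group are not disturbed.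

Step 11
Reactants: 18 methyl ketone
Product: 19 enol triflate (C7(OTf)=C14H2)
Conditions: N-(5-chloropyridin-2-yl)bis(trifluoromethanesulfonyl)imide, then KN(SiMe3)2 added last, THF, −78 °C; aq. NH4Cl
Reagents that add atoms: N-(5-chloropyridin-2-yl)bis(trifluoromethanesulfonyl)imide, O=S(=O)(N(c1ccc(Cl)cn1)S(=O)(=O)C(F)(F)F)C(F)(F)F
Why: Kinetic deprotonation on the methyl side by the hindered amide base and O-sulfonylation give the 1,1-disubstituted enol triflate. Adding the base last keeps the enolate short-lived, so attack on the neighbouring acetate or equilibration to the C6 enolate should not compete.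

Step 12
Reactants: 20 4-methylpent-3-en-1-ol
Product: 21 4-methylpent-3-enal
Conditions: Dess–Martin periodinane, NaHCO3, CH2Cl2, 0 °C; used at once as a solution
Reagents that add atoms: none
Why: Dess–Martin oxidation of a primary alcohol; buffered, neutral conditions avoid migration of the β,γ-double bond into conjugation.

Step 13
Reactants: 19 enol triflate; 21 4-methylpent-3-enal
Product: 22 allylic alcohol (both C8 epimers)
Conditions: CrCl2 (excess), NiCl2 (cat.), DMF, rt
Reagents that add atoms: none
Why: Nozaki–Hiyama–Kishi coupling: zerovalent nickel formed in situ inserts into the C–OTf bond, the alkenyl group passes to trivalent chromium and adds to the aldehyde only; acetate, epoxide and silyl ether are tolerated.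

Step 14
Reactants: 22 allylic alcohol
Product: 23 enone (C8 ketone conjugated with C7=C14)
Conditions: Dess–Martin periodinane, NaHCO3, CH2Cl2, 0 °C
Reagents that add atoms: none
Why: Dess–Martin oxidation of the allylic alcohol merges both C8 epimers into one ketone without base, so the doubly activated C9 methylene is not isomerised.

Step 15
Reactants: 23 enone
Product: 24 (8S)-allylic alcohol
Conditions: (R)-1-methyl-3,3-diphenyltetrahydro-1H,3H-pyrrolo[1,2-c][1,3,2]oxazaborole [(R)-Me-CBS, 0.3 equiv], catecholborane, toluene, −78 °C
Reagents that add atoms: none
Why: Corey–Bakshi–Shibata 1,2-reduction; the branched alkenyl group acts as the large substituent and the C9 methylene as the small one, so the (R)-catalyst should deliver hydride to the face that gives the (8S) carbinol.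

Step 16
Reactants: 24 (8S)-allylic alcohol
Product: 25 (8S)-5,8-diol (C4 triethylsilyl ether)
Conditions: iBu2AlH, CH2Cl2, −78 °C; aq. KNaC4H4O6
Reagents that add atoms: none
Why: Reductive cleavage of the acetate at low temperature; no free alkoxide base is present, so the silyl group on the cis-neighbouring O4 should not migrate and the hindered epoxide is not reduced.

Step 17
Reactants: 25 (8S)-5,8-diol; 26 angelic acid
Product: 27 C8 mono-angelate (free C5 hydroxyl, C4 triethylsilyl ether, C10=C11 olefin)
Conditions: 26 (1.1 equiv), 2,4,6-trichlorobenzoyl chloride, Et3N, toluene, rt; then 25, 50 °C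
Reagents that add atoms: none
Why: Acylation through the mixed 2,4,6-trichlorobenzoic anhydride (Yamaguchi-type esterification) without a nucleophilic catalyst, the variant under which the (Z)-olefin of angelic acid does not isomerise. With a small excess of acyl donor and moderate heating the open allylic C8 hydroxyl should react well before the C5 hydroxyl, which is flanked by the cis silyl ether and the cis C6 chain; any bis-ester formed is already the product of step 18.

Step 18
Reactants: 27 C8 mono-angelate; 26 angelic acid
Product: 28 5,8-bis-angelate (C4 triethylsilyl ether, C10=C11 olefin)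
Conditions: 26 (4 equiv), 2,4,6-trichlorobenzoyl chloride, Et3N, toluene, rt; then 27, 80 °C
Reagents that add atoms: none
Why: The same mixed-anhydride esterification, now with excess acyl donor and heating to overcome the hindrance at C5; no nucleophilic catalyst is present, so both angelates should keep their (Z) geometry. The silyl ether on O4 leaves O5 as the only free hydroxyl.

Step 19
Reactants: 28 bis-angelate
Product: 29 C4 triethylsilyl ether of 30 [(10R)-10,11-epoxide]
Conditions: 1,2:4,5-di-O-isopropylidene-β-D-erythro-2,3-hexodiulo-2,6-pyranose (D-fructose-derived ketone, 0.3 equiv), Oxone (2KHSO5·KHSO4·K2SO4), K2CO3, Bu4NHSO4, aq. Na2B4O7 buffer, MeCN–CH2(OMe)2, 0 °C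
Reagents that add atoms: potassium peroxymonosulfate, [K+].OOS(=O)(=O)[O-]
Why: Shi epoxidation: the chiral dioxirane attacks the only electron-rich trisubstituted olefin through the spiro transition state, and the D-fructose-derived catalyst is expected to give the (R) configuration at C10 as with other 2-methylalk-2-enes. The angelate olefins and the 1,1-disubstituted olefin beside the C8 ester are too electron-poor to compete.

Step 20
Reactants: 29 silyl ether
Product: 30 CNP0235377.1
Conditions: HF·pyridine, pyridine (excess), THF, 0 °C → rt
Reagents that add atoms: none
Why: Fluoride-mediated cleavage of the triethylsilyl ether under buffered, weakly acidic conditions, which avoid the alkoxide that would trigger acyl shift from O5 to O4 and are mild enough to leave trisubstituted epoxides closed.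

## Compound list

1 | (E)-2-methylbut-2-enal | C/C=C(\C)C=O | starting material
2 | (1E)-1-(tert-butyldimethylsilyloxy)-2-methylbuta-1,3-diene | C=C/C(C)=C/O[Si](C)(C)C(C)(C)C | intermediate
3 | furfural | O=Cc1ccco1 | starting material
4 | furfural endoperoxide (2,3,7-trioxabicyclo[2.2.1]hept-5-ene-1-carbaldehyde, racemic) | O=CC12C=CC(OO1)O2 | intermediate
5 | 5-hydroxyfuran-2(5H)-one (racemic) | O=C1C=CC(O)O1 | intermediate
6 | (−)-menthol, (1R,2S,5R) | CC(C)[C@@H]1CC[C@@H](C)C[C@H]1O | starting material
7 | (5R)-5-[(1R,2S,5R)-menthyloxy]furan-2(5H)-one | O=C1C=C[C@H](O[C@@H]2C[C@H](C)CC[C@H]2C(C)C)O1 | intermediate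
8 | (3R,3aR,7R,7aR)-7-(tert-butyldimethylsilyloxy)-3-[(1R,2S,5R)-menthyloxy]-6-methyl-3a,4,7,7a-tetrahydro-2-benzofuran-1(3H)-one (silyloxy group, lactone carbonyl carbon and acetal carbon all cis; menthyloxy cis to the ring-fusion hydrogens) | O=C1O[C@@H](O[C@@H]3C[C@H](C)CC[C@H]3C(C)C)[C@@H]2CC=C(C)[C@H](O[Si](C)(C)C(C)(C)C)[C@H]12 | intermediate
9 | methyl (1R,2R,6R)-6-(dimethoxymethyl)-2-hydroxy-3-methylcyclohex-3-ene-1-carboxylate | COC(OC)[C@@H]1CC=C(C)[C@H](O)[C@@H]1C(=O)OC | intermediate
10 | (1R,2R,6R)-6-(dimethoxymethyl)-2-hydroxy-N-methoxy-N,3-dimethylcyclohex-3-ene-1-carboxamide (Weinreb amide) | COC(OC)[C@@H]1CC=C(C)[C@H](O)[C@@H]1C(=O)N(C)OC | intermediate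
11 | 1-[(1R,2R,6R)-6-(dimethoxymethyl)-2-hydroxy-3-methylcyclohex-3-en-1-yl]ethan-1-one | COC(OC)[C@@H]1CC=C(C)[C@H](O)[C@@H]1C(C)=O | intermediate
12 | epoxy ketone: cis-2,3-epoxide of 11 (epoxide oxygen, C4 hydroxyl, C5 acetyl and C6 acetal carbon on one face) | COC(OC)[C@@H]1C[C@@H]2O[C@]2(C)[C@H](O)[C@@H]1C(C)=O | intermediate
13 | epoxy acetate: C5 acetate, free C4 hydroxyl, cis-2,3-epoxide, C7 dimethyl acetal, all cis | COC(OC)[C@@H]1C[C@@H]2O[C@]2(C)[C@H](O)[C@@H]1OC(C)=O | intermediate
14 | C4 triethylsilyl ether of 13 | COC(OC)[C@@H]1C[C@@H]2O[C@]2(C)[C@H](O[Si](CC)(CC)CC)[C@@H]1OC(C)=O | intermediate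
15 | 1-(C7-methoxyalkyl)-2,6-dimethylpyridinium triflate derived from 14 (C7 epimers) | COC([n+]1c(C)cccc1C)[C@@H]1C[C@@H]2O[C@]2(C)[C@H](O[Si](CC)(CC)CC)[C@@H]1OC(C)=O.[O-]S(=O)(=O)C(F)(F)F | intermediate
16 | aldehyde: C7 formyl on C6, C4 triethylsilyl ether, C5 acetate, cis-2,3-epoxide, all cis | O=C[C@@H]1C[C@@H]2O[C@]2(C)[C@H](O[Si](CC)(CC)CC)[C@@H]1OC(C)=O | intermediate
17 | C7 methyl carbinol of 16 (both C7 epimers) | CC(O)[C@@H]1C[C@@H]2O[C@]2(C)[C@H](O[Si](CC)(CC)CC)[C@@H]1OC(C)=O | intermediate
18 | C7 methyl ketone (6-acetyl; ring as in 16) | CC(=O)[C@@H]1C[C@@H]2O[C@]2(C)[C@H](O[Si](CC)(CC)CC)[C@@H]1OC(C)=O | intermediate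
19 | enol triflate: C7(OSO2CF3)=C14H2 on C6 (ring as in 16) | C=C(OS(=O)(=O)C(F)(F)F)[C@@H]1C[C@@H]2O[C@]2(C)[C@H](O[Si](CC)(CC)CC)[C@@H]1OC(C)=O | intermediate
20 | 4-methylpent-3-en-1-ol | CC(C)=CCCO | starting material
21 | 4-methylpent-3-enal | CC(C)=CCC=O | intermediate
22 | allylic alcohol: C7(=C14H2)–C8H(OH)–C9H2–C10H=C11Me2 chain on C6, both C8 epimers (ring as in 16) | C=C(C(O)CC=C(C)C)[C@@H]1C[C@@H]2O[C@]2(C)[C@H](O[Si](CC)(CC)CC)[C@@H]1OC(C)=O | intermediate
23 | enone: C8 ketone of 22 | C=C(C(=O)CC=C(C)C)[C@@H]1C[C@@H]2O[C@]2(C)[C@H](O[Si](CC)(CC)CC)[C@@H]1OC(C)=O | intermediate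
24 | (8S)-allylic alcohol (C5 acetate, C4 triethylsilyl ether) | C=C([C@H](CC=C(C)C)O)[C@@H]1C[C@@H]2O[C@]2(C)[C@H](O[Si](CC)(CC)CC)[C@@H]1OC(C)=O | intermediate
25 | (8S)-5,8-diol (C4 triethylsilyl ether, cis-2,3-epoxide) | C=C([C@H](CC=C(C)C)O)[C@@H]1C[C@@H]2O[C@]2(C)[C@H](O[Si](CC)(CC)CC)[C@@H]1O | intermediate
26 | angelic acid, (Z)-2-methylbut-2-enoic acid | C/C=C(/C)C(=O)O | starting material
27 | C8 mono-angelate of 25 (free C5 hydroxyl, C4 triethylsilyl ether, C10=C11 olefin) | C=C([C@H](CC=C(C)C)OC(=O)/C(C)=C\C)[C@@H]1C[C@@H]2O[C@]2(C)[C@H](O[Si](CC)(CC)CC)[C@@H]1O | intermediate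
28 | 5,8-bis-angelate (C4 triethylsilyl ether, C10=C11 olefin) | C=C([C@H](CC=C(C)C)OC(=O)/C(C)=C\C)[C@@H]1C[C@@H]2O[C@]2(C)[C@H](O[Si](CC)(CC)CC)[C@@H]1OC(=O)/C(C)=C\C | intermediate
29 | C4 triethylsilyl ether of 30 [(10R)-10,11-epoxide] | C=C([C@H](C[C@H]1OC1(C)C)OC(=O)/C(C)=C\C)[C@@H]1C[C@@H]2O[C@]2(C)[C@H](O[Si](CC)(CC)CC)[C@@H]1OC(=O)/C(C)=C\C | intermediate
30 | CNP0235377.1: (2S,3R,4R,5R,6S,8S,10R)-2,3:10,11-diepoxy-4-hydroxybisabol-7(14)-ene-5,8-diyl bis[(Z)-2-methylbut-2-enoate] (bisabolane numbering) | C=C([C@H](C[C@H]1OC1(C)C)OC(=O)/C(C)=C\C)[C@@H]1C[C@@H]2O[C@]2(C)[C@H](O)[C@@H]1OC(=O)/C(C)=C\C | target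

## Step count and least certain steps

Total: 20 steps. Longest linear sequence: 18 steps from furfural 3 (steps 2–11 and 13–20); steps 1 and 12 prepare the diene and the aldehyde.

**Step 4 (key step).** The most likely failure is thermal loss of the diene (silyl transfer, oligomerisation) before the moderately reactive, β-substituted butenolide is consumed. The 2-methyl group crowds the reacting silyloxy terminus and prolonged heating is needed; erosion of endo selectivity at higher temperature is the second concern. The fallback sets out from 1 and 7 and changes the diene class to an enol acetate, which tolerates harder heating. Aldehyde 1 is converted with isopropenyl acetate and catalytic TsOH into (1E)-1-acetoxy-2-methylbuta-1,3-diene F1. F1 forms the same two bonds with 7 and gives the acetoxy adduct F2. The acidic methanolysis of step 5 removes the acetate as well and rejoins the route at 9.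

**Step 5.** The most likely failure is capture of the C7 oxocarbenium ion by the C4 hydroxyl once the silyl ether has been lost, giving a bridged acetal that would block the later hydroxyl-directed epoxidation. The two groups are cis-1,3 on the ring and acid is present throughout. The fallback sets out from 8. A mild acetal exchange (pyridinium p-toluenesulfonate, MeOH, 0 °C) should stop at the carboxylic acid with the silyl ether intact, the acid acetal F3. Me3SiCHN2 then gives the methyl ester acetal F4. Bu4NF buffered with AcOH frees the hydroxyl under conditions where acetal exchange cannot occur, and the route is rejoined at 9.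

**Step 6.** The most likely failure is slow aminolysis of the ester, which is flanked by two cis substituents, so that direct Grignard addition to the ester and over-addition compete. The fallback sets out from 9. Petasis methylenation (Cp2TiMe2, toluene, 70 °C) converts the ester into the methyl enol ether F5. Hydrolysis of this enol ether, which is far more acid-labile than the acetal (oxalic acid, wet THF, 0 °C), gives 11.

**Step 7.** The most likely failure is poor facial selectivity in the epoxidation. The face that must be attacked carries all three ring substituents, and the C4 hydroxyl may be engaged in a hydrogen bond to the acetyl group instead of to the peracid. A slow Baeyer–Villiger stage at the hindered ketone is the second concern. The fallback sets out from 11 and separates the two oxidations. VO(acac)2 with tBuOOH epoxidises through the alkoxide bound to pentavalent vanadium, the more strongly directed mode, and gives 12, now isolated. A buffered peracid (CF3CO3H, Na2HPO4) then performs the Baeyer–Villiger step to 13. This detour passes only through listed compounds (F0).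

**Step 15.** The most likely failure is insufficient catalyst control, because the two ketone substituents differ less in size than in standard cases, or migration of the C10=C11 bond into conjugation under the Lewis-acidic conditions. The fallback sets out from 23. Luche reduction (NaBH4, CeCl3, MeOH, −78 °C) gives 24 together with its (8R)-allylic alcohol epimer F6. After separation, F6 is inverted by a Mitsunobu reaction with benzoic acid to the (8S)-benzoate F7. iBu2AlH as in step 16 cleaves benzoate and acetate together and reaches 25.

**Step 18.** The most likely failure is incomplete acylation of the hindered C5 hydroxyl, and prolonged heating with excess mixed anhydride risks Z to E isomerisation of the angelate already in place at C8 as well as of the acyl donor. The fallback sets out from 27 and activates the alcohol instead of the acid. Angelic acid 26 is dehydrated with N,N′-dicyclohexylcarbodiimide to angelic anhydride F8. LiN(SiMe3)2 is then added at −78 °C to a THF solution of 27 and F8, so that the lithium alkoxide at O5 is acylated as it forms, before the silyl group can shift from O4; this reaches 28.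

## Further compounds

F1 | step 4 | (1E)-1-acetoxy-2-methylbuta-1,3-diene | C=C/C(C)=C/OC(C)=O
F2 | step 4 | acetoxy adduct (C4 acetate analogue of 8) | O=C1O[C@@H](O[C@@H]3C[C@H](C)CC[C@H]3C(C)C)[C@@H]2CC=C(C)[C@H](OC(C)=O)[C@H]12
F3 | step 5 | acid acetal (C5 carboxylic acid, C7 dimethyl acetal, C4 tert-butyldimethylsilyl ether) | COC(OC)[C@@H]1CC=C(C)[C@H](O[Si](C)(C)C(C)(C)C)[C@@H]1C(=O)O
F4 | step 5 | methyl ester acetal (C4 tert-butyldimethylsilyl ether of 9) | COC(OC)[C@@H]1CC=C(C)[C@H](O[Si](C)(C)C(C)(C)C)[C@@H]1C(=O)OC
F5 | step 6 | methyl enol ether (C5 1-methoxyvinyl analogue of 11) | COC(OC)[C@@H]1CC=C(C)[C@H](O)[C@@H]1C(=C)OC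
F0 | step 7 | none | none
F6 | step 15 | (8R)-allylic alcohol (C8 epimer of 24) | C=C([C@@H](CC=C(C)C)O)[C@@H]1C[C@@H]2O[C@]2(C)[C@H](O[Si](CC)(CC)CC)[C@@H]1OC(C)=O
F7 | step 15 | (8S)-benzoate of 24 | C=C([C@H](CC=C(C)C)OC(=O)c1ccccc1)[C@@H]1C[C@@H]2O[C@]2(C)[C@H](O[Si](CC)(CC)CC)[C@@H]1OC(C)=O
F8 | step 18 | angelic anhydride, (Z,Z)-2-methylbut-2-enoic anhydride | C/C=C(/C)C(=O)OC(=O)/C(C)=C\C
A1 | alternative 1 | (−)-shikimic acid | C1[C@H]([C@@H]([C@@H](C=C1C(=O)O)O)O)O
A2 | alternative 1 | keto mesylate (C3 ketone, C2 mesylate, C4 p-methoxybenzyl ether) | COC(=O)C1=C[C@@H](OCc2ccc(OC)cc2)C(=O)[C@H](OS(C)(=O)=O)C1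
A3 | alternative 1 | epoxy enoate | COC(=O)C1=C[C@@H](OCc2ccc(OC)cc2)[C@@]3(C)O[C@H]3C1
A4 | alternative 2 | 6-methyl-6-vinyl δ-lactone with cis acetonide | O=C1C[C@H]2OC(C)(C)O[C@H]2[C@](C)(C=C)O1
A5 | alternative 2 | cis-fused acetonide cyclohexene C6 carboxylic acid | O=C(O)[C@@H]1CC=C(C)[C@@H]2OC(C)(C)O[C@H]12
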